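The flavonol is disconnected at O1–C8a and C4–C4a: ring A arrives as a 3-methoxyaryne and C2–C4 plus ring B as an arylpropiolic acid. In one operation the aryne inserts into the carboxyl C–O bond, putting the carboxylate oxygen on C8a (flanked only by H-8) and the acyl carbon on C4a (beside the C5 methoxy group), so the adjacent O1/C4 pattern of ring A is fixed by aryne polarisation alone. The precursors are a 7-O-MOM o-silylaryl triflate, obtained through a desymmetrising retro-Brook shift, and the (R)-configured, MOM-protected ring B propiolic acid. Amine-mediated closure of ring C, C3 hydroxylation and acetal removal complete the route.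

Key step: step 12

Remark: flavone numbering is used for rings A and C (O1, C2–C4, C4a, C5–C8, C8a), ring B is primed and the side chain is C1''–C4''; isopropenylmagnesium bromide is taken as the commercial THF solution.

Step 1
Reactants: 1 2,3-dimethoxyphenol
Product: 2 2,3-dimethoxy-1,4-benzoquinone
Conditions: (KSO3)2NO (2.2 equiv), aq. KH2PO4, acetone/H2O, 0 °C to rt
Reagents that add atoms: potassium nitrosodisulfonate, [O]N(S(=O)(=O)[O-])S(=O)(=O)[O-].[K+].[K+]
Why: Teuber oxidation, in which the nitroxyl radical removes the phenolic hydrogen and a second equivalent couples at the free para carbon and then leaves as imidodisulfonate, giving the symmetric para-quinone.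

Step 2
Reactants: 2 2,3-dimethoxy-1,4-benzoquinone
Product: 4 5-bromo-2,3-dimethoxy-1,4-benzoquinone, via dibromide 3 (not isolated)
Conditions: Br2 (1.0 equiv), AcOH, rt; then NaOAc, rt
Reagents that add atoms: bromine, BrBr
Why: Bromine addition to the unsubstituted enedione double bond followed by base-induced loss of HBr (addition–elimination) gives the monobromoquinone, and the two ring CH positions are equivalent so no regiochemical question arises.

Step 3
Reactants: 4 5-bromo-2,3-dimethoxy-1,4-benzoquinone
Product: 5 5-bromo-2,3-dimethoxybenzene-1,4-diol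
Conditions: Na2S2O4, H2O/EtOAc, rt, under N2
Reagents that add atoms: none
Why: Dithionite reduction of a quinone to its hydroquinone is fast and leaves the aryl bromide and the methyl ethers untouched.

Step 4
Reactants: 5 5-bromo-2,3-dimethoxybenzene-1,4-diol
Product: 9 4-hydroxy-2,3-dimethoxy-6-(trimethylsilyl)phenyl trifluoromethanesulfonate, via bis(trimethylsilyl) ether 6 (not isolated), via lithium silylphenoxide 7 (not isolated), via silyl ether triflate 8 (not isolated)
Conditions: HMDS, THF, 70 °C, then evaporate; n-BuLi (1.1 equiv), THF, −78 °C; Tf2O (1.1 equiv), −78 to 0 °C; aq. NaHCO3/MeOH work-up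
Reagents that add atoms: hexamethyldisilazane, C[Si](C)(C)N[Si](C)(C)C; trifluoromethanesulfonic anhydride, O=S(=O)(OS(=O)(=O)C(F)(F)F)C(F)(F)F
Why: Bromine–lithium exchange triggers a retro-Brook 1,3 O-to-C silyl shift that can only start from the oxygen ortho to bromine, so the lithium phenoxide that is triflated is distinguished from the remote silyl ether (hydrolysed on work-up) and the two hydroxyls of the hydroquinone are told apart without a statistical protection.

Step 5
Reactants: 9 4-hydroxy-2,3-dimethoxy-6-(trimethylsilyl)phenyl trifluoromethanesulfonate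
Product: 10 2,3-dimethoxy-4-(methoxymethoxy)-6-(trimethylsilyl)phenyl trifluoromethanesulfonate
Conditions: MOMCl, i-Pr2NEt, CH2Cl2, 0 °C to rt
Reagents that add atoms: chloromethyl methyl ether, COCCl
Why: O-alkylation of the only free phenol under amine base (Williamson-type acetal formation), with the aryl silane and the triflate inert in the absence of fluoride.

Step 6
Reactants: 11 (2-methoxyphenyl)acetic acid
Product: 12 (5-iodo-2-methoxyphenyl)acetic acid
Conditions: NIS (1.05 equiv), TFA (0.3 equiv), MeCN, rt
Reagents that add atoms: N-iodosuccinimide, O=C1CCC(=O)N1I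
Why: Electrophilic aromatic iodination occurs para to the methoxy group, the dominant director, which is the position later joined to C2.

Step 7
Reactants: 12 (5-iodo-2-methoxyphenyl)acetic acid
Product: 14 2-(5-iodo-2-methoxyphenyl)-N-methoxy-N-methylacetamide, via acyl imidazole 13 (not isolated)
Conditions: CDI, CH2Cl2, rt; then MeNH(OMe)·HCl, rt
Reagents that add atoms: N,O-dimethylhydroxylamine hydrochloride, CNOC.Cl
Why: Amide formation through acyl imidazole activation, a mild acylation that needs no acid chloride.

Step 8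
Reactants: 14 2-(5-iodo-2-methoxyphenyl)-N-methoxy-N-methylacetamide; 15 isopropenylmagnesium bromide
Product: 16 1-(5-iodo-2-methoxyphenyl)-3-methylbut-3-en-2-one
Conditions: 15 (2 equiv), THF, −20 to 0 °C; inverse quench into cold 1 M HCl
Reagents that add atoms: none
Why: Weinreb ketone synthesis, in which the N-methoxy-N-methyl amide stops the addition at the ketone stage and the alkenyl Grignard reagent does not exchange with the aryl iodide at this temperature.

Step 9
Reactants: 16 1-(5-iodo-2-methoxyphenyl)-3-methylbut-3-en-2-one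
Product: 17 (2R)-1-(5-iodo-2-methoxyphenyl)-3-methylbut-3-en-2-ol
Conditions: (S)-Me-CBS oxazaborolidine ((S)-1-methyl-3,3-diphenyltetrahydro-1H,3H-pyrrolo[1,2-c][1,3,2]oxazaborole, 0.2 equiv), catecholborane (1.5 equiv), toluene, −78 °C; MeOH, then aq. NaOH wash
Reagents that add atoms: none
Why: Corey–Bakshi–Shibata reduction, in which the α-branched isopropenyl group acts as the large substituent and the benzylic CH2 as the small one, so the (S)-catalyst should deliver hydride to the face that gives the R carbinol, while catecholborane at low temperature reduces only the carbonyl.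

Step 10
Reactants: 17 (2R)-1-(5-iodo-2-methoxyphenyl)-3-methylbut-3-en-2-ol
Product: 18 4-iodo-1-methoxy-2-[(2R)-2-(methoxymethoxy)-3-methylbut-3-en-1-yl]benzene
Conditions: MOMCl, i-Pr2NEt, Bu4NI (cat.), CH2Cl2, 0 °C to rt
Reagents that add atoms: chloromethyl methyl ether, COCCl
Why: O-alkylation to the methoxymethyl acetal breaks no bond at C2'', so the configuration is kept, and this acetal tolerates fluoride, amide base and peroxide in the later steps.

Step 11
Reactants: 18 4-iodo-1-methoxy-2-[(2R)-2-(methoxymethoxy)-3-methylbut-3-en-1-yl]benzene; 19 propiolic acid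
Product: 20 3-{4-methoxy-3-[(2R)-2-(methoxymethoxy)-3-methylbut-3-en-1-yl]phenyl}prop-2-ynoic acid
Conditions: Pd(PPh3)4 (5 mol %), DBU (2.5 equiv), DMSO, 30 °C; cold aq. citric acid
Reagents that add atoms: none
Why: Copper-free Sonogashira-type coupling of an aryl iodide with the propiolate anion runs near room temperature, below the temperature at which arylpropiolic acids decarboxylate.

Step 12
Reactants: 20 3-{4-methoxy-3-[(2R)-2-(methoxymethoxy)-3-methylbut-3-en-1-yl]phenyl}prop-2-ynoic acid; 10 2,3-dimethoxy-4-(methoxymethoxy)-6-(trimethylsilyl)phenyl trifluoromethanesulfonate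
Product: 23 1-[2-hydroxy-5,6-dimethoxy-4-(methoxymethoxy)phenyl]-3-{4-methoxy-3-[(2R)-2-(methoxymethoxy)-3-methylbut-3-en-1-yl]phenyl}prop-2-yn-1-one, via caesium carboxylate 21 (not isolated), via aryne 22 (not isolated)
Conditions: 20, Cs2CO3 (0.5 equiv), MeOH, rt, then evaporate and dry (PhMe azeotrope); CsF (3 equiv), 18-crown-6 (0.5 equiv), THF, 65 °C, slow addition of 10 (1.5 equiv); sat. aq. NH4Cl, 0 °C
Reagents that add atoms: none
Why: Fluoride attack on silicon expels triflate from 10 to give aryne 22, the carboxylate oxygen of 21 adds to C8a, the C4a aryl anion attacks the neighbouring ester carbonyl through a four-membered alkoxide, and this opens to the C8a phenoxide and the C4a ynone (an aryne-triggered acyl shift of the ortho-Fries type). The closest known reaction type is the insertion of arynes into the C–O bond of carboxylic acids to give o-hydroxyaryl ketones, here extended within that class to an alkynoic acid and a tetrasubstituted aryne. No ring is closed and no stereocentre is formed, and the remote C2'' centre is not touched. The step needs regioselective addition to an unsymmetrical aryne: the inductively withdrawing C5 methoxy group next to C4a distorts the triple bond so that the nucleophile enters at the distal C8a and charge builds at C4a, while H-8 on the other side gives no bias and the C6 and C7 oxygens are too remote to override it. It also needs acyl transfer to outrun protonation of the aryl anion, which the dry preformed caesium salt in an aprotic ether (no free acid, no acetonitrile) should secure. Under these conditions the product stays as its phenoxide, which cannot cyclise without a proton source, so the open ynone should be isolated after the cold quench, and any flavone formed early is simply the product of step 13.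

Step 13
Reactants: 23 1-[2-hydroxy-5,6-dimethoxy-4-(methoxymethoxy)phenyl]-3-{4-methoxy-3-[(2R)-2-(methoxymethoxy)-3-methylbut-3-en-1-yl]phenyl}prop-2-yn-1-one
Product: 25 5,6-dimethoxy-7-(methoxymethoxy)-2-{4-methoxy-3-[(2R)-2-(methoxymethoxy)-3-methylbut-3-en-1-yl]phenyl}-4H-chromen-4-one, via enaminone 24 (not isolated)
Conditions: Et2NH (5 equiv), EtOH, rt to 50 °C
Reagents that add atoms: none
Why: Conjugate addition of the secondary amine gives a β-amino enone in which only the β-carbon is electrophilic, so the C8a hydroxyl closes ring C by 6-endo addition–elimination (oxa-Michael addition, then amine loss) and the 5-exo aurone pathway is shut off.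

Step 14
Reactants: 25 5,6-dimethoxy-7-(methoxymethoxy)-2-{4-methoxy-3-[(2R)-2-(methoxymethoxy)-3-methylbut-3-en-1-yl]phenyl}-4H-chromen-4-one
Product: 28 3-hydroxy-5,6-dimethoxy-7-(methoxymethoxy)-2-{4-methoxy-3-[(2R)-2-(methoxymethoxy)-3-methylbut-3-en-1-yl]phenyl}-4H-chromen-4-one, via 3-lithioflavone 26 (not isolated), via dimethyl boronate 27 (not isolated)
Conditions: LDA (LiN(i-Pr)2, 2 equiv), THF, −78 °C; B(OMe)3 (3 equiv), −78 to 0 °C; AcOH, 30% H2O2, 0 °C to rt
Reagents that add atoms: hydrogen peroxide, OO
Why: Carbonyl-directed deprotonation at C3 (known for methoxylated flavones, where ring A hydrogens between two oxygens do not compete), borylation and boronate oxidation with 1,2-migration to oxygen turn C3–H into C3–OH, and acidic peroxide leaves the isopropenyl group alone.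

Step 15
Reactants: 28 3-hydroxy-5,6-dimethoxy-7-(methoxymethoxy)-2-{4-methoxy-3-[(2R)-2-(methoxymethoxy)-3-methylbut-3-en-1-yl]phenyl}-4H-chromen-4-one
Product: 29 3,7-dihydroxy-2-{3-[(2R)-2-hydroxy-3-methylbut-3-en-1-yl]-4-methoxyphenyl}-5,6-dimethoxy-4H-chromen-4-one
Conditions: 3 M aq. HCl, MeOH/THF, 40 °C
Reagents that add atoms: none
Why: Acid-catalysed acetal exchange with methanol removes the phenolic and the secondary MOM groups without breaking the C2''–O bond, so the R configuration is retained, and dilute acid at this temperature should not protonate the 1,1-disubstituted alkene.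

Compound list
1 | 2,3-dimethoxyphenol | COc1cccc(O)c1OC | starting material
2 | 2,3-dimethoxy-1,4-benzoquinone | COC1=C(OC)C(=O)C=CC1=O | intermediate
3 | trans-5,6-dibromo-2,3-dimethoxycyclohex-2-ene-1,4-dione (racemic, one enantiomer drawn) | COC1=C(OC)C(=O)[C@H](Br)[C@@H](Br)C1=O | intermediate
4 | 5-bromo-2,3-dimethoxy-1,4-benzoquinone | COC1=C(OC)C(=O)C(Br)=CC1=O | intermediate
5 | 5-bromo-2,3-dimethoxybenzene-1,4-diol | COc1c(O)cc(Br)c(O)c1OC | intermediate
6 | [(5-bromo-2,3-dimethoxy-1,4-phenylene)bis(oxy)]bis(trimethylsilane) | COc1c(O[Si](C)(C)C)cc(Br)c(O[Si](C)(C)C)c1OC | intermediate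
7 | lithium 2,3-dimethoxy-6-(trimethylsilyl)-4-[(trimethylsilyl)oxy]phenoxide | COc1c(O[Si](C)(C)C)cc([Si](C)(C)C)c([O-])c1OC.[Li+] | intermediate
8 | 2,3-dimethoxy-6-(trimethylsilyl)-4-[(trimethylsilyl)oxy]phenyl trifluoromethanesulfonate | COc1c(O[Si](C)(C)C)cc([Si](C)(C)C)c(OS(=O)(=O)C(F)(F)F)c1OC | intermediate
9 | 4-hydroxy-2,3-dimethoxy-6-(trimethylsilyl)phenyl trifluoromethanesulfonate | COc1c(O)cc([Si](C)(C)C)c(OS(=O)(=O)C(F)(F)F)c1OC | intermediate
10 | 2,3-dimethoxy-4-(methoxymethoxy)-6-(trimethylsilyl)phenyl trifluoromethanesulfonate (ring A aryne precursor) | COCOc1cc([Si](C)(C)C)c(OS(=O)(=O)C(F)(F)F)c(OC)c1OC | intermediate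
11 | (2-methoxyphenyl)acetic acid | COc1ccccc1CC(=O)O | starting material
12 | (5-iodo-2-methoxyphenyl)acetic acid | COc1ccc(I)cc1CC(=O)O | intermediate
13 | 1-(1H-imidazol-1-yl)-2-(5-iodo-2-methoxyphenyl)ethan-1-one | COc1ccc(I)cc1CC(=O)n1ccnc1 | intermediate
14 | 2-(5-iodo-2-methoxyphenyl)-N-methoxy-N-methylacetamide | COc1ccc(I)cc1CC(=O)N(C)OC | intermediate
15 | isopropenylmagnesium bromide | C=C(C)[Mg]Br | starting material
16 | 1-(5-iodo-2-methoxyphenyl)-3-methylbut-3-en-2-one | C=C(C)C(=O)Cc1cc(I)ccc1OC | intermediate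
17 | (2R)-1-(5-iodo-2-methoxyphenyl)-3-methylbut-3-en-2-ol | C=C(C)[C@H](O)Cc1cc(I)ccc1OC | intermediate
18 | 4-iodo-1-methoxy-2-[(2R)-2-(methoxymethoxy)-3-methylbut-3-en-1-yl]benzene | C=C(C)[C@H](OCOC)Cc1cc(I)ccc1OC | intermediate
19 | propiolic acid | C#CC(=O)O | starting material
20 | 3-{4-methoxy-3-[(2R)-2-(methoxymethoxy)-3-methylbut-3-en-1-yl]phenyl}prop-2-ynoic acid | C=C(C)[C@H](OCOC)Cc1cc(C#CC(=O)O)ccc1OC | intermediate
21 | caesium 3-{4-methoxy-3-[(2R)-2-(methoxymethoxy)-3-methylbut-3-en-1-yl]phenyl}prop-2-ynoate | C=C(C)[C@H](OCOC)Cc1cc(C#CC(=O)[O-])ccc1OC.[Cs+] | intermediate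
22 | 1,2-didehydro-3,4-dimethoxy-5-(methoxymethoxy)benzene (aryne across C4a–C8a) | COCOC1=CC#CC(OC)=C1OC | intermediate
23 | 1-[2-hydroxy-5,6-dimethoxy-4-(methoxymethoxy)phenyl]-3-{4-methoxy-3-[(2R)-2-(methoxymethoxy)-3-methylbut-3-en-1-yl]phenyl}prop-2-yn-1-one | C=C(C)[C@H](OCOC)Cc1cc(C#CC(=O)c2c(O)cc(OCOC)c(OC)c2OC)ccc1OC | intermediate
24 | 3-(diethylamino)-1-[2-hydroxy-5,6-dimethoxy-4-(methoxymethoxy)phenyl]-3-{4-methoxy-3-[(2R)-2-(methoxymethoxy)-3-methylbut-3-en-1-yl]phenyl}prop-2-en-1-one (alkene geometry not defined) | C=C(C)[C@H](OCOC)Cc1cc(C(=CC(=O)c2c(O)cc(OCOC)c(OC)c2OC)N(CC)CC)ccc1OC | intermediate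
25 | 5,6-dimethoxy-7-(methoxymethoxy)-2-{4-methoxy-3-[(2R)-2-(methoxymethoxy)-3-methylbut-3-en-1-yl]phenyl}-4H-chromen-4-one | C=C(C)[C@H](OCOC)Cc1cc(-c2cc(=O)c3c(OC)c(OC)c(OCOC)cc3o2)ccc1OC | intermediate
26 | 3-lithio derivative of 25 | C=C(C)[C@H](OCOC)Cc1cc(-c2oc3cc(OCOC)c(OC)c(OC)c3c(=O)c2[Li])ccc1OC | intermediate
27 | dimethyl boronate of 25 at C3 | C=C(C)[C@H](OCOC)Cc1cc(-c2oc3cc(OCOC)c(OC)c(OC)c3c(=O)c2B(OC)OC)ccc1OC | intermediate
28 | 3-hydroxy-5,6-dimethoxy-7-(methoxymethoxy)-2-{4-methoxy-3-[(2R)-2-(methoxymethoxy)-3-methylbut-3-en-1-yl]phenyl}-4H-chromen-4-one | C=C(C)[C@H](OCOC)Cc1cc(-c2oc3cc(OCOC)c(OC)c(OC)c3c(=O)c2O)ccc1OC | intermediate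
29 | 3,7-dihydroxy-2-{3-[(2R)-2-hydroxy-3-methylbut-3-en-1-yl]-4-methoxyphenyl}-5,6-dimethoxy-4H-chromen-4-one | C=C(C)[C@H](O)Cc1cc(-c2oc3cc(O)c(OC)c(OC)c3c(=O)c2O)ccc1OC | target

Total step count: 15 (ring A precursor steps 1–5, ring B acid steps 6–11, union and completion steps 12–15).
Longest linear sequence: 10 steps (steps 6–15, from 11 to 29).

Steps most likely to fail

Step 12. The C4a aryl anion may be protonated before it attacks the ester carbonyl, leaving simple O-arylation. It may also add to the alkyne instead of the carbonyl, the propiolate may decarboxylate on heating, and the product phenoxide may be arylated by excess aryne. The fallback keeps the same aryne polarisation but forms the C4–C4a bond with a one-carbon partner, setting out from 10 and 20 and returning at 23. Aryne generation from 10 with CsF in DMF at rt inserts the aryne into the formamide C=O bond (oxygen to C8a, carbon to C4a), and aqueous hydrolysis should give 6-hydroxy-2,3-dimethoxy-4-(methoxymethoxy)benzaldehyde F1. Acid 20 is protodecarboxylated (CuCl cat., Et3N, MeCN, 60 °C) to 4-ethynyl-1-methoxy-2-[(2R)-2-(methoxymethoxy)-3-methylbut-3-en-1-yl]benzene F2. The lithium acetylide of F2 (n-BuLi, THF, −78 °C) is added to the pre-formed lithium phenoxide of F1 to give the propargylic alcohol 1-[2-hydroxy-5,6-dimethoxy-4-(methoxymethoxy)phenyl]-3-{4-methoxy-3-[(2R)-2-(methoxymethoxy)-3-methylbut-3-en-1-yl]phenyl}prop-2-yn-1-ol F3 as a mixture of carbinol epimers. Oxidation with MnO2 in CH2Cl2 then gives 23.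

Step 14. Deprotonation may occur at C8 beside the MOM ether instead of at C3, the amide base may add at C2 and open ring C, or the lithio species may be trapped incompletely by the borate. The fallback makes the C3 enolate by reduction and not by deprotonation, setting out from 25 and returning at 28. Conjugate reduction with LiBH(s-Bu)3 in THF at −78 °C is followed in the same flask by enolate hydroxylation with 3-phenyl-2-(phenylsulfonyl)oxaziridine. This should give 3-hydroxy-5,6-dimethoxy-7-(methoxymethoxy)-2-{4-methoxy-3-[(2R)-2-(methoxymethoxy)-3-methylbut-3-en-1-yl]phenyl}chroman-4-one F4 as a mixture of 2,3-trans diastereomers. Dess–Martin oxidation of the C3 alcohol gives the 3,4-dione, which enolises to flavonol 28; neither reagent attacks the isopropenyl group.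

Step 9. The catalyst may discriminate poorly between the benzylic CH2 and the isopropenyl group, lowering the enantiomeric excess, or the alkene may be hydroborated. The fallback sets the centre by kinetic resolution, setting out from 16 and returning at 17. Luche reduction (NaBH4, CeCl3·7H2O, MeOH, −40 °C) gives racemic 1-(5-iodo-2-methoxyphenyl)-3-methylbut-3-en-2-ol F5. Sharpless kinetic resolution (Ti(O-i-Pr)4, L-(+)-diisopropyl tartrate, t-BuOOH 0.6 equiv, 4 Å molecular sieves, CH2Cl2, −20 °C) should epoxidise the S enantiomer faster and leave (R)-17. The same resolution can also upgrade scalemic material from step 9.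

Further compounds
F1 | step 12 | 6-hydroxy-2,3-dimethoxy-4-(methoxymethoxy)benzaldehyde | COCOc1cc(O)c(C=O)c(OC)c1OC
F2 | step 12 | 4-ethynyl-1-methoxy-2-[(2R)-2-(methoxymethoxy)-3-methylbut-3-en-1-yl]benzene | C=C(C)[C@H](OCOC)Cc1cc(C#C)ccc1OC
F3 | step 12 | 1-[2-hydroxy-5,6-dimethoxy-4-(methoxymethoxy)phenyl]-3-{4-methoxy-3-[(2R)-2-(methoxymethoxy)-3-methylbut-3-en-1-yl]phenyl}prop-2-yn-1-ol (carbinol epimers) | C=C(C)[C@H](OCOC)Cc1cc(C#CC(O)c2c(O)cc(OCOC)c(OC)c2OC)ccc1OC
F4 | step 14 | 3-hydroxy-5,6-dimethoxy-7-(methoxymethoxy)-2-{4-methoxy-3-[(2R)-2-(methoxymethoxy)-3-methylbut-3-en-1-yl]phenyl}chroman-4-one (2,3-trans diastereomers) | C=C(C)[C@H](OCOC)Cc1cc(C2Oc3cc(OCOC)c(OC)c(OC)c3C(=O)C2O)ccc1OC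
F5 | step 9 | racemic 1-(5-iodo-2-methoxyphenyl)-3-methylbut-3-en-2-ol | C=C(C)C(O)Cc1cc(I)ccc1OC
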